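The route disconnects the angular methyl C15 as the methylene of a cyclopropane spanning C1 and C5 (daucane numbering). In one operation, a hydroxyl-directed Simmons–Smith reaction on the C1=C5 ring-fusion alkene forms C1–C15 and C5–C15 and sets both ring-fusion carbons from the C4 carbinol. It exploits the fact that C15 on quaternary C1 of the five-membered ring is cis to the C4 tertiary hydroxyl, while C5 carries hydrogen beside the oxygenated C6 of the seven-membered ring. The substrate is a bicyclo[5.3.0]decadiene with a C4 isopropyl carbinol, the tetrasubstituted C1=C5 alkene, a C6 silyl ether and the C8=C9 alkene. A C6 ketone later lets lithium in ammonia cut C5–C15.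

Key step: step 10

Remark on numbering: locants follow daucane numbering: five-membered ring C1–C5 (C15 on C1; isopropyl and hydroxyl on C4), seven-membered ring C1, C10, C9, C8, C7, C6, C5 (C14 on C8); β is the face that carries C15.
Remark on the chemistry: the seven-membered ring is closed by metathesis of an acyclic ketone made by a catalytic asymmetric glyoxylate-ene reaction, because this fixes the C8 methyl position and the (R) configuration at C6 by connectivity, with no resolution and no regiochemical question.

Step 1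
Reactants: 1 ethyl glyoxylate; 2 2-methylpropene
Product: 3 ethyl (2R)-2-hydroxy-4-methylpent-4-enoate
Conditions: (R)-BINOL (10 mol%), TiCl2(OiPr)2 (10 mol%), 4 Å MS, CH2Cl2, −30 °C
Reagents that add atoms: none
Why: Catalytic asymmetric glyoxylate-ene (carbonyl-ene) reaction: the BINOL–titanium Lewis acid activates the aldehyde and shields one enantioface, so ene transfer from 2-methylpropene should set the (R)-carbinol (later C6) and install the methallyl unit that becomes C7, C8 and C14.

Step 2
Reactants: 3 ethyl (2R)-2-hydroxy-4-methylpent-4-enoate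
Product: 4 ethyl (2R)-2-[(tert-butyldimethylsilyl)oxy]-4-methylpent-4-enoate
Conditions: TBSCl, imidazole, DMF, 23 °C
Reagents that add atoms: tert-butyldimethylsilyl chloride, CC(C)(C)[Si](C)(C)Cl
Why: Imidazole-promoted silylation of a secondary alcohol, which does not touch the stereocentre.

Step 3
Reactants: 4 ethyl (2R)-2-[(tert-butyldimethylsilyl)oxy]-4-methylpent-4-enoate
Product: 5 (2R)-2-[(tert-butyldimethylsilyl)oxy]-N-methoxy-N,4-dimethylpent-4-enamide
Conditions: MeNH(OMe)·HCl, i-PrMgCl, THF, −20 → 0 °C
Reagents that add atoms: N,O-dimethylhydroxylamine hydrochloride, Cl.CNOC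
Why: Direct ester-to-Weinreb-amide aminolysis by the chloromagnesium amide, a standard transformation of α-silyloxy esters that should proceed at low temperature without enolising the α-stereocentre.

Step 4
Reactants: 5 (2R)-2-[(tert-butyldimethylsilyl)oxy]-N-methoxy-N,4-dimethylpent-4-enamide; 6 but-3-en-1-ylmagnesium bromide
Product: 7 (4R)-4-[(tert-butyldimethylsilyl)oxy]-2-methylnona-1,8-dien-5-one
Conditions: THF, 0 °C; aq. NH4Cl
Reagents that add atoms: none
Why: Weinreb ketone synthesis: the chelated tetrahedral adduct survives until work-up, so a single addition should give the ketone carrying C1, C10 and C9 on one side and C6–C8 on the other.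

Step 5
Reactants: 7 (4R)-4-[(tert-butyldimethylsilyl)oxy]-2-methylnona-1,8-dien-5-one
Product: 8 (2R)-2-[(tert-butyldimethylsilyl)oxy]-4-methylcyclohept-4-en-1-one
Conditions: second-generation Grubbs catalyst RuCl2(H2IMes)(PCy3)(=CHPh) (3 mol%), CH2Cl2 (5 mM), 40 °C
Reagents that add atoms: none
Why: Ring-closing olefin metathesis of a monosubstituted with a 1,1-disubstituted alkene, driven by loss of ethylene, should close the seven-membered ring with the trisubstituted C8=C9 alkene in the only position the connectivity allows.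

Step 6
Reactants: 8 (2R)-2-[(tert-butyldimethylsilyl)oxy]-4-methylcyclohept-4-en-1-one
Product: 10 (7R)-7-[(tert-butyldimethylsilyl)oxy]-5-methylcyclohepta-1,4-dien-1-yl trifluoromethanesulfonate, via potassium enolate 9 (not isolated)
Conditions: KN(SiMe3)2, THF, −78 °C; then PhNTf2, −78 → 0 °C
Reagents that add atoms: N-phenylbis(trifluoromethanesulfonimide), O=S(=O)(N(c1ccccc1)S(=O)(=O)C(F)(F)F)C(F)(F)F
Why: Kinetic enolate formation and O-triflation: the hindered base should remove a proton from the open α'-methylene (C1) and not from the silyloxy-bearing C6, so the enol triflate forms toward C1 and C6 keeps its configuration.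

Step 7
Reactants: 10 (7R)-7-[(tert-butyldimethylsilyl)oxy]-5-methylcyclohepta-1,4-dien-1-yl trifluoromethanesulfonate; 11 tributyl(vinyl)stannane
Product: 12 1-[(7R)-7-[(tert-butyldimethylsilyl)oxy]-5-methylcyclohepta-1,4-dien-1-yl]prop-2-en-1-one
Conditions: Pd(PPh3)4 (5 mol%), LiCl, CO (1 atm), THF, 55 °C
Reagents that add atoms: carbon monoxide, [C-]#[O+]
Why: Carbonylative Stille coupling: oxidative addition of the vinyl triflate to zerovalent palladium, CO insertion, vinyl transfer from tin and reductive elimination should give the cross-conjugated divinyl ketone in which the inserted carbon is C4.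

Step 8
Reactants: 12 1-[(7R)-7-[(tert-butyldimethylsilyl)oxy]-5-methylcyclohepta-1,4-dien-1-yl]prop-2-en-1-one
Product: 13 (8R)-8-[(tert-butyldimethylsilyl)oxy]-6-methyl-3,4,7,8-tetrahydroazulen-1(2H)-one (C4 ketone, C1=C5 and C8=C9 alkenes, 6R silyl ether)
Conditions: SnCl4 (1.1 equiv), CH2Cl2, −78 → 0 °C; aq. NaHCO3
Reagents that add atoms: none
Why: Nazarov cyclisation: the Lewis acid-bound dienone reacts as a pentadienyl cation, conrotatory 4π electrocyclisation joins C1 to C2, and loss of the C1 proton should leave the alkene in the tetrasubstituted C1=C5 position conjugated with the C4 ketone, with C6 untouched.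

Step 9
Reactants: 13 (8R)-8-[(tert-butyldimethylsilyl)oxy]-6-methyl-3,4,7,8-tetrahydroazulen-1(2H)-one
Product: 14 (1R,8R)-8-[(tert-butyldimethylsilyl)oxy]-6-methyl-1-(propan-2-yl)-1,2,3,4,7,8-hexahydroazulen-1-ol (daucane locants 4R,6R; C4 hydroxyl cis to the C6 silyloxy group)
Conditions: i-PrMgCl, CeCl3 (anhydrous), THF, −78 °C; aq. NH4Cl
Reagents that add atoms: isopropylmagnesium chloride, CC(C)[Mg]Cl
Why: Organocerium 1,2-addition to an enolisable enone: the weakly basic isopropylcerium reagent should add to the C4 carbonyl without enolisation, reduction or conjugate addition, and from the face opposite the C6 silyloxy group (pseudo-axial to avoid the carbonyl oxygen), which places the new hydroxyl cis to the C6 oxygen (4R).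

Step 10
Reactants: 14 (1R,8R)-8-[(tert-butyldimethylsilyl)oxy]-6-methyl-1-(propan-2-yl)-1,2,3,4,7,8-hexahydroazulen-1-ol
Product: 16 (1R,6R,7R,8R)-6-[(tert-butyldimethylsilyl)oxy]-4-methyl-8-(propan-2-yl)tricyclo[5.3.1.0^{1,7}]undec-3-en-8-ol (daucane locants 1R,4R,5R,6R; C15 methylene bridging C1 and C5 on the face of the C4 hydroxyl), via ethylzinc alkoxide 15 (not isolated)
Conditions: Et2Zn (3 equiv), CH2I2 (4 equiv), CH2Cl2, −10 → 23 °C; aq. NH4Cl
Reagents that add atoms: diiodomethane, ICI
Why: Simmons–Smith cyclopropanation in its diethylzinc form: Et2Zn first turns the C4 hydroxyl into ethylzinc alkoxide 15, which holds the iodomethylzinc carbenoid over the adjacent C1=C5 bond, and the methylene is passed on in a concerted butterfly-type transition state. The closest known reaction type is the hydroxyl-directed cyclopropanation of cyclic tertiary allylic alcohols at tetrasubstituted ring-fusion alkenes. The three-membered ring C1–C15–C5 closes by a concerted (2+1) addition in which both C–C bonds form on one alkene face, so no exo or endo mode of ring closure applies. The new quaternary stereocentres C1 and C5 are both set by C4, because the zinc-bound oxygen delivers C15 to its own β face (1R,5R). The step needs face selectivity and chemoselectivity over the C8=C9 alkene: the first is secured by the alkoxide anchor (the C6 silyl ether lies on the same face but cannot bind zinc), the second by the rate gain of the directed tetrasubstituted alkene over the remote trisubstituted one with a limited excess of carbenoid.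

Step 11
Reactants: 16 (1R,6R,7R,8R)-6-[(tert-butyldimethylsilyl)oxy]-4-methyl-8-(propan-2-yl)tricyclo[5.3.1.0^{1,7}]undec-3-en-8-ol
Product: 17 (1R,6R,7R,8R)-4-methyl-8-(propan-2-yl)tricyclo[5.3.1.0^{1,7}]undec-3-ene-6,8-diol
Conditions: Bu4NF, THF, 23 → 50 °C; aq. NH4Cl
Reagents that add atoms: none
Why: Fluoride-mediated desilylation under basic, non-ionising conditions should free the C6 alcohol without opening the acid-sensitive cyclopropylcarbinol.

Step 12
Reactants: 17 (1R,6R,7R,8R)-4-methyl-8-(propan-2-yl)tricyclo[5.3.1.0^{1,7}]undec-3-ene-6,8-diol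
Product: 18 (1R,7S,8R)-8-hydroxy-4-methyl-8-(propan-2-yl)tricyclo[5.3.1.0^{1,7}]undec-3-en-6-one (daucane locants 1R,4R,5S; C6 ketone beside the cyclopropane)
Conditions: Dess–Martin periodinane, NaHCO3, CH2Cl2, 0 → 23 °C
Reagents that add atoms: none
Why: Dess–Martin oxidation of the secondary alcohol under buffered conditions; the tertiary C4 alcohol cannot be oxidised, and the relay stereocentre C6 is erased as planned.

Step 13
Reactants: 18 (1R,7S,8R)-8-hydroxy-4-methyl-8-(propan-2-yl)tricyclo[5.3.1.0^{1,7}]undec-3-en-6-one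
Product: 21 (1R,4R,5R)-4-hydroxydauc-8-en-6-one (4β-hydroxy-5αH; trans-fused), via dilithium enolate 19 (not isolated), via cis-fused ketone 20 (not isolated)
Conditions: Li, NH3(l), THF, −78 °C; solid NH4Cl; then DBU (0.2 equiv), toluene, 23 °C
Reagents that add atoms: none
Why: Dissolving-metal reductive cleavage of a conjugated cyclopropyl ketone: the ketyl radical anion should break C5–C15, the cyclopropane bond that stands out of the seven-membered ring and overlaps best with the C6 π system, leaving C15 as the β-methyl on C1 and the C5=C6 enolate 19; protonation and amidine-base equilibration at C5 should then settle the trans ring fusion, in which C6 lies beside the small C4 hydroxyl and away from the isopropyl group.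

Step 14
Reactants: 21 (1R,4R,5R)-4-hydroxydauc-8-en-6-one
Product: 22 (1R,4R,5S,6S)-dauc-8-ene-4,6-diol (4β,6α-diol)
Conditions: Me4NBH(OAc)3, MeCN/AcOH (1:1), −20 °C
Reagents that add atoms: none
Why: Evans–Saksena hydroxyl-directed reduction: the acetoxyborohydride exchanges onto the C4 hydroxyl and delivers hydride intramolecularly to the β face of the C6 carbonyl, which should give the 6α-alcohol (anti 1,3-diol, 6S).

Step 15
Reactants: 22 (1R,4R,5S,6S)-dauc-8-ene-4,6-diol
Product: 23 (1R,4R,5S,6S,8R,9S)-8,9-epoxydaucane-4,6-diol (8α,9α-epoxide)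
Conditions: VO(acac)2 (5 mol%), t-BuOOH, CH2Cl2, 0 → 23 °C
Reagents that add atoms: tert-butyl hydroperoxide, CC(C)(C)OO
Why: Vanadium-catalysed hydroxyl-directed epoxidation: the homoallylic 6α-hydroxyl binds the vanadium alkylperoxide and should deliver oxygen to the α face of C8=C9, which is also the face away from C15 (8R,9S).

Step 16
Reactants: 23 (1R,4R,5S,6S,8R,9S)-8,9-epoxydaucane-4,6-diol; 24 4-acetoxybenzoic acid
Product: 25 (1R,4R,5S,6S,8R,9S)-6-(4-acetoxybenzoyloxy)-8,9-epoxydaucan-4-ol
Conditions: EDC·HCl, DMAP (0.1 equiv), CH2Cl2, 0 → 23 °C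
Reagents that add atoms: none
Why: Steglich esterification: the carbodiimide-activated acid should acylate the secondary C6 hydroxyl and leave the tertiary C4 hydroxyl and the epoxide alone under neutral conditions.

Step 17
Reactants: 25 (1R,4R,5S,6S,8R,9S)-6-(4-acetoxybenzoyloxy)-8,9-epoxydaucan-4-ol
Product: 26 (1R,4R,5S,6S,8R,9S)-8,9-epoxy-6-(4-hydroxybenzoyloxy)daucan-4-ol
Conditions: K2CO3 (1.2 equiv), MeOH, 0 °C; aq. NH4Cl
Reagents that add atoms: none
Why: Chemoselective methanolysis (transesterification) of the activated aryl acetate, which should be much faster than attack on the hindered secondary benzoate, the latter being further deactivated once the phenoxide forms.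

Compound list
1 | ethyl glyoxylate (ethyl 2-oxoacetate) | CCOC(=O)C=O | starting material
2 | 2-methylpropene (isobutylene) | CC(C)=C | starting material
3 | ethyl (2R)-2-hydroxy-4-methylpent-4-enoate | CCOC(=O)[C@H](O)CC(C)=C | intermediate
4 | ethyl (2R)-2-[(tert-butyldimethylsilyl)oxy]-4-methylpent-4-enoate | CCOC(=O)[C@H](O[Si](C)(C)C(C)(C)C)CC(C)=C | intermediate
5 | (2R)-2-[(tert-butyldimethylsilyl)oxy]-N-methoxy-N,4-dimethylpent-4-enamide | CON(C)C(=O)[C@H](O[Si](C)(C)C(C)(C)C)CC(C)=C | intermediate
6 | but-3-en-1-ylmagnesium bromide | C=CCC[Mg]Br | starting material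
7 | (4R)-4-[(tert-butyldimethylsilyl)oxy]-2-methylnona-1,8-dien-5-one | C=CCCC(=O)[C@H](O[Si](C)(C)C(C)(C)C)CC(C)=C | intermediate
8 | (2R)-2-[(tert-butyldimethylsilyl)oxy]-4-methylcyclohept-4-en-1-one | O=C1CCC=C(C)C[C@H]1O[Si](C)(C)C(C)(C)C | intermediate
9 | potassium (7R)-7-[(tert-butyldimethylsilyl)oxy]-5-methylcyclohepta-1,4-dien-1-olate | [K+].[O-]C1=CCC=C(C)C[C@H]1O[Si](C)(C)C(C)(C)C | intermediate (not isolated)
10 | (7R)-7-[(tert-butyldimethylsilyl)oxy]-5-methylcyclohepta-1,4-dien-1-yl trifluoromethanesulfonate | O=S(=O)(OC1=CCC=C(C)C[C@H]1O[Si](C)(C)C(C)(C)C)C(F)(F)F | intermediate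
11 | tributyl(vinyl)stannane | CCCC[Sn](CCCC)(CCCC)C=C | starting material
12 | 1-[(7R)-7-[(tert-butyldimethylsilyl)oxy]-5-methylcyclohepta-1,4-dien-1-yl]prop-2-en-1-one | C=CC(=O)C1=CCC=C(C)C[C@H]1O[Si](C)(C)C(C)(C)C | intermediate
13 | (8R)-8-[(tert-butyldimethylsilyl)oxy]-6-methyl-3,4,7,8-tetrahydroazulen-1(2H)-one | O=C1CCC2=C1[C@H](O[Si](C)(C)C(C)(C)C)CC(C)=CC2 | intermediate
14 | (1R,8R)-8-[(tert-butyldimethylsilyl)oxy]-6-methyl-1-(propan-2-yl)-1,2,3,4,7,8-hexahydroazulen-1-ol (key-step precursor) | CC(C)[C@]1(O)CCC2=C1[C@H](O[Si](C)(C)C(C)(C)C)CC(C)=CC2 | intermediate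
15 | ethylzinc alkoxide of 14 (C4–O–ZnEt) | CC[Zn]O[C@@]1(C(C)C)CCC2=C1[C@H](O[Si](C)(C)C(C)(C)C)CC(C)=CC2 | intermediate (not isolated)
16 | (1R,6R,7R,8R)-6-[(tert-butyldimethylsilyl)oxy]-4-methyl-8-(propan-2-yl)tricyclo[5.3.1.0^{1,7}]undec-3-en-8-ol (key-step product) | CC(C)[C@]1(O)CC[C@@]23C[C@@]12[C@H](O[Si](C)(C)C(C)(C)C)CC(C)=CC3 | intermediate
17 | (1R,6R,7R,8R)-4-methyl-8-(propan-2-yl)tricyclo[5.3.1.0^{1,7}]undec-3-ene-6,8-diol | CC(C)[C@]1(O)CC[C@@]23C[C@@]12[C@H](O)CC(C)=CC3 | intermediate
18 | (1R,7S,8R)-8-hydroxy-4-methyl-8-(propan-2-yl)tricyclo[5.3.1.0^{1,7}]undec-3-en-6-one | CC(C)[C@]1(O)CC[C@@]23C[C@@]12C(=O)CC(C)=CC3 | intermediate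
19 | dilithium salt of the C4 alkoxide and C5=C6 enolate of 4-hydroxydauc-8-en-6-one | [Li+].[Li+].CC(C)[C@]1([O-])CC[C@]2(C)CC=C(C)CC([O-])=C12 | intermediate (not isolated)
20 | (1R,4R,5S)-4-hydroxydauc-8-en-6-one (cis-fused C5 epimer, 5βH) | CC(C)[C@]1(O)CC[C@]2(C)CC=C(C)CC(=O)[C@@H]21 | intermediate (not isolated)
21 | (1R,4R,5R)-4-hydroxydauc-8-en-6-one (trans-fused, 4β-hydroxy-5αH) | CC(C)[C@]1(O)CC[C@]2(C)CC=C(C)CC(=O)[C@H]21 | intermediate
22 | (1R,4R,5S,6S)-dauc-8-ene-4,6-diol (4β,6α) | CC(C)[C@]1(O)CC[C@]2(C)CC=C(C)C[C@H](O)[C@H]21 | intermediate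
23 | (1R,4R,5S,6S,8R,9S)-8,9-epoxydaucane-4,6-diol (8α,9α-epoxide) | CC(C)[C@]1(O)CC[C@]2(C)C[C@@H]3O[C@]3(C)C[C@H](O)[C@H]21 | intermediate
24 | 4-acetoxybenzoic acid | CC(=O)Oc1ccc(cc1)C(O)=O | starting material
25 | (1R,4R,5S,6S,8R,9S)-6-(4-acetoxybenzoyloxy)-8,9-epoxydaucan-4-ol | CC(C)[C@]1(O)CC[C@]2(C)C[C@@H]3O[C@]3(C)C[C@H](OC(=O)c3ccc(OC(C)=O)cc3)[C@H]21 | intermediate
26 | (1R,4R,5S,6S,8R,9S)-8,9-epoxy-6-(4-hydroxybenzoyloxy)daucan-4-ol | CC(C)[C@]1(O)CC[C@]2(C)C[C@@H]3O[C@]3(C)C[C@H](OC(=O)c3ccc(O)cc3)[C@H]21 | target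

Total step count: 17
Longest linear sequence: 17 steps (1 → 26)

Steps most likely to fail

Step 10 (key step). What may go wrong: slow methylene transfer to the crowded tetrasubstituted alkene while the bulky silyl ether sits on the reacting face, with competing cyclopropanation of the C8=C9 alkene or zinc iodide-promoted ionisation of the tertiary allylic alcohol. Fallback, setting out from 14 and returning at 17: the silyl ether is removed first with Bu4NF in THF to give the syn allylic diol F1. Its two cis hydroxyls, the tertiary one on C4 and the secondary allylic one on C6 directly beside C5, are both turned into zinc alkoxides by Et2Zn and together guide the carbenoid from CH2I2 to the β face, with no silyl group in the way. The product is diol 17, so step 11 is omitted and the route goes on at step 12.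

Step 8. What may go wrong: Lewis acid-induced loss of the silyl ether, polymerisation of the unsubstituted vinyl ketone, or proton loss toward C2 or C6 in place of C1. Fallback, setting out from 5 and returning at 13: the five-membered ring is built first and without acid. Amide 5 is reduced with i-Bu2AlH (THF, −78 °C) to aldehyde F2, homologated with dimethyl (1-diazo-2-oxopropyl)phosphonate and K2CO3 in MeOH (Ohira–Bestmann) to alkyne F3, and allylated at the alkyne terminus (allyl bromide, CuI, K2CO3, NaI, DMF) to enyne F4. An intermolecular Pauson–Khand reaction (Co2(CO)8, then ethylene and N-methylmorpholine N-oxide in CH2Cl2) should place the bulkier silyloxy-bearing substituent beside the new carbonyl and give cyclopentenone F5. Ring-closing metathesis of its allyl and methallyl arms (second-generation Grubbs catalyst) then closes the seven-membered ring and arrives at 13.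

Step 13. What may go wrong: electron transfer cleaving the ring-fusion bond C1–C5 in place of C5–C15, over-reduction at C6, or migration of the C8=C9 alkene toward the ketone while C5 is equilibrated. Fallback, setting out from 14 and returning at 21: C15 is brought in by conjugate addition, with no cyclopropane to cleave. The allylic diol F1 (from 14 and Bu4NF, as above) is oxidised at its secondary allylic alcohol with MnO2 to dienone F6. Me2CuLi with BF3·OEt2 (THF, −78 °C) should add the methyl group to C1 from the β face, opposite the C4 isopropyl group and on the side of the C4 alkoxide. Protonation of the resulting enolate at C5 at low temperature, anti to the metal-bridged alkoxide, then leads to 21 without a strongly reducing medium; this fallback does not remove the alkene-migration risk if base equilibration is still needed.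

Further compounds
F1 | step 10 | (1R,8R)-6-methyl-1-(propan-2-yl)-1,2,3,4,7,8-hexahydroazulene-1,8-diol (syn allylic diol; daucane locants 4R,6R) | CC(C)[C@]1(O)CCC2=C1[C@H](O)CC(C)=CC2
F2 | step 8 | (2R)-2-[(tert-butyldimethylsilyl)oxy]-4-methylpent-4-enal | O=C[C@H](O[Si](C)(C)C(C)(C)C)CC(C)=C
F3 | step 8 | (3R)-3-[(tert-butyldimethylsilyl)oxy]-5-methylhex-5-en-1-yne | C#C[C@H](O[Si](C)(C)C(C)(C)C)CC(C)=C
F4 | step 8 | (6R)-6-[(tert-butyldimethylsilyl)oxy]-8-methylnona-1,8-dien-4-yne | C=CCC#C[C@H](O[Si](C)(C)C(C)(C)C)CC(C)=C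
F5 | step 8 | 2-[(1R)-1-[(tert-butyldimethylsilyl)oxy]-3-methylbut-3-en-1-yl]-3-(prop-2-en-1-yl)cyclopent-2-en-1-one | O=C1CCC(CC=C)=C1[C@H](O[Si](C)(C)C(C)(C)C)CC(C)=C
F6 | step 13 | (3R)-3-hydroxy-6-methyl-3-(propan-2-yl)-2,3,5,8-tetrahydroazulen-4(1H)-one (C6 ketone conjugated with C1=C5; daucane locant 4R) | CC(C)[C@]1(O)CCC2=C1C(=O)CC(C)=CC2
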